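**Plan**

1. Ring A (the seven-membered enoate lactone) is cut last, at the C1=C2 alkene and at the ester O–C4 bond. This works because C4 is a gem-dimethyl carbon on C5 (the Markovnikov carbon of an isopropenyl group) and C1 sits on the quaternary C10 (the inner carbon of a vinyl group), so the O–C(=O)–CH unit of crotonic acid can bridge a ring-B 1,5-diene.
2. The cage is then cut at C19–C20 (vinyl-radical closure of cyclopentane ring F onto a ring-D-fused butenolide), at ring D (C13–C15 and C16=C19, Michael/methylation/Horner–Wadsworth–Emmons annulation), at C8–C19 (vinylogous Mukaiyama aldol) and at ring C (Robinson annulation).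
3. Forward order: ring B (conjugate addition, α-vinylation) → ring C → quaternary C8 → ring D with lactone ring E → ethynyl on C11 and C9–H → ring F with the exocyclic methylene → ring A.
4. Stereochemistry: C5 comes from a copper-catalysed asymmetric conjugate addition and every other centre is relayed from it. C10 is set anti to C5, C8 anti to the axial C10 methyl, C13 by methylation anti to the C8 acyl group, C9 and C11 by hydride and proton delivery to the open face, and C19 and C16 by the geometry of the radical ring closure.

Key step: step 13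

Remark on the chemistry: the ligand enantiomer that gives the S centre is meant in step 1. Locants are for description only. Ring A is C1=C2–C3(=O)–O–C4(Me2)–C5–C10 and ring B is C5–C6–C7–C8–C9–C10(Me). C11 is the CH between C9, C12 and C20; C12 the ketone; C13 the C–CH3 carbon; C14 the CH2 between C13 and C8; C15 the CH2 between C13 and C16; C16 the lactone α-CH; C17 the lactone C=O; C18 the OCH2 on C19; C19 the quaternary carbon bonded to C8, C16, C18 and C20; C20 the carbon that bears =CH2. Ring C is C8–C9–C11–C12–C13–C14, ring D is C8–C14–C13–C15–C16–C19, ring E is the γ-lactone, ring F is C8–C9–C11–C20–C19. β is the face of ring B that carries the C10 methyl group.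

**Route**

Step 1
Reactants: 1 2-methylcyclohex-2-en-1-one; 2 isopropenylmagnesium bromide; 3 chlorotrimethylsilane
Product: 4 (S)-trimethyl{[2-methyl-3-(prop-1-en-2-yl)cyclohex-1-en-1-yl]oxy}silane
Conditions: CuBr·SMe2 (5 mol %), 1-[2-(diphenylphosphino)ferrocenyl]ethyldicyclohexylphosphine (Josiphos, 6 mol %; enantiomer chosen for the C5 configuration of 4), Me3SiCl, t-BuOMe, −78 °C; Et3N quench
Reagents that add atoms: isopropenylmagnesium bromide (CC(=C)[Mg]Br); chlorotrimethylsilane (C[Si](C)(C)Cl)
Why: Copper-catalysed asymmetric conjugate addition of a Grignard reagent to a cyclic enone with a ferrocenyl diphosphine ligand should set C5, and silylation in the flask fixes the enolate toward C10.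

Step 2
Reactants: 4 silyl enol ether; 5 bromoethene
Product: 6 (2S,3S)-2-ethenyl-2-methyl-3-(prop-1-en-2-yl)cyclohexan-1-one
Conditions: MeLi, THF, 0 °C; ZnCl2; then CH2=CHBr, Pd2(dba)3 (2 mol %), P(t-Bu)3 (8 mol %), THF, 25 °C
Reagents that add atoms: bromoethene (C=CBr)
Why: Palladium-catalysed α-alkenylation of the regiodefined zinc enolate (Negishi-type coupling) should build the quaternary C10, the vinyl group entering anti to the neighbouring isopropenyl group (trans).

Step 3
Reactants: 6 ring-B ketone; 7 but-3-en-2-one
Product: 9 bicyclic enone (ring B fused to cyclohexenone ring C; C8 epimers), via diketone 8 (not isolated)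
Conditions: NaOEt (0.2 equiv), EtOH, −10 → 25 °C; then KOH, MeOH, 60 °C
Reagents that add atoms: but-3-en-2-one (CC(=O)C=C)
Why: Robinson annulation (Michael addition, then aldol condensation) should work because ketone 6 can enolise only toward C8; the C8–H centre is left as a mixture since it becomes planar in step 4.

Step 4
Reactants: 9 bicyclic enone; 10 tert-butyldimethylsilyl trifluoromethanesulfonate
Product: 11 extended silyl dienol ether (C12–OSi; C11=C12 and C8=C9)
Conditions: TBSOTf, Et3N, CH2Cl2, 0 → 25 °C
Reagents that add atoms: tert-butyldimethylsilyl trifluoromethanesulfonate (CC(C)(C)[Si](C)(C)OS(=O)(=O)C(F)(F)F)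
Why: Soft enolisation under equilibrating conditions should give the linear silyl dienol ether, the only γ-hydrogen being on C8 because C10 is quaternary.

Step 5
Reactants: 11 silyl dienol ether; 12 2,2-dimethoxyacetaldehyde
Product: 13 γ-aldol adduct (enone with a 1-hydroxy-2,2-dimethoxyethyl group on the α face of C8; carbinol epimers)
Conditions: anhydrous (MeO)2CHCHO, BF3·OEt2, CH2Cl2, −78 °C; aq NaHCO3
Reagents that add atoms: 2,2-dimethoxyacetaldehyde (COC(OC)C=O)
Why: Vinylogous Mukaiyama aldol addition at the γ-carbon should rebuild the enone and create the quaternary C8, the aldehyde approaching anti to the axial C10 methyl group so that C19 lies on the α face.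

Step 6
Reactants: 13 γ-aldol adduct
Product: 14 α-keto acetal (C8–C(=O)–CH(OMe)2)
Conditions: Dess–Martin periodinane, NaHCO3, CH2Cl2, 25 °C
Reagents that add atoms: none
Why: Dess–Martin oxidation of the secondary alcohol removes the carbinol centre and gives a ketone whose acetal C–H is too hindered and too weakly acidic to compete in the next enolisation.

Step 7
Reactants: 14 α-keto acetal; 15 ethyl 2-(diethoxyphosphoryl)acrylate; 16 iodomethane
Product: 19 tricyclic keto ester (ring D closed; ethyl ester on C16; dimethoxymethyl on C19; 13β-methyl), via Michael adduct 17 (not isolated), via methylated phosphonate 18 (not isolated)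
Conditions: LiN(i-Pr)2 (1.0 equiv), THF, −78 °C; 15; LiN(i-Pr)2 (1.1 equiv), −78 °C; MeI; −78 → 25 °C
Reagents that add atoms: ethyl 2-(diethoxyphosphoryl)acrylate (C=C(C(=O)OCC)P(=O)(OCC)OCC); iodomethane (CI)
Why: In this tandem Michael addition/enolate methylation/intramolecular Horner–Wadsworth–Emmons olefination the kinetic α′-enolate at C13 adds to the vinylphosphonate, the dianion is methylated at the more reactive C13 enolate anti to the axial C8 acyl group (methyl β, side chain α), and the phosphonate carbanion then condenses with the syn C19 ketone to close ring D.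

Step 8
Reactants: 19 tricyclic keto ester
Product: 21 butenolide enone (lactone ring E fused to ring D at C16=C19), via aldehyde 20 (not isolated)
Conditions: 1 M HCl, THF, 25 °C; then NaBH4, MeOH/CH2Cl2, −78 °C; AcOH, 25 °C
Reagents that add atoms: water (O)
Why: Acetal hydrolysis, chemoselective 1,2-reduction of the aldehyde at low temperature (the hindered enone is slower) and lactonisation of the (Z)-γ-hydroxy enoate should give the butenolide.

Step 9
Reactants: 21 butenolide enone; 22 iodine
Product: 23 α-iodoenone (iodine on C11)
Conditions: I2, pyridine, CH2Cl2, 25 °C, dark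
Reagents that add atoms: iodine (II)
Why: Pyridine-mediated α-iodination of an enone (addition–elimination) should functionalise C11, the only enone α-position that bears hydrogen.

Step 10
Reactants: 23 α-iodoenone; 24 ethynyltrimethylsilane
Product: 26 ethynyl enone (ethynyl on C11), via silylalkyne 25 (not isolated)
Conditions: HC≡CSiMe3, PdCl2(PPh3)2, CuI, i-Pr2NH, THF, 25 °C; then K2CO3, MeOH, 0 °C
Reagents that add atoms: ethynyltrimethylsilane (C#C[Si](C)(C)C)
Why: Sonogashira coupling and protodesilylation put C20 and its future methylene carbon on the sp2 carbon C11, so no stereocentre is at stake in this step.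

Step 11
Reactants: 26 ethynyl enone
Product: 27 saturated ketone (9β-H; ethynyl on C11 endo, on the side of the butenolide)
Conditions: [(Ph3P)CuH]6 (excess), toluene, 25 °C; AcOH, −40 °C
Reagents that add atoms: none
Why: Copper hydride conjugate reduction should deliver hydride to C9 and then the proton to C11 from the exposed β face of the bicyclo[3.3.1]nonene, since ring D covers the α face, which sets 9β-H and leaves the ethynyl group endo.

Step 12
Reactants: 27 saturated ketone
Product: 29 cage diene (rings C to F complete; exocyclic methylene on C20; 10α-vinyl; 5β-isopropenyl), via vinylstannane 28 (not isolated)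
Conditions: Bu3SnH (slow addition), AIBN (cat.), benzene, 80 °C; then CF3CO2H, CH2Cl2, 0 °C
Reagents that add atoms: none
Why: In this hydrostannylative vinyl-radical cyclisation Bu3Sn• adds to the terminal alkyne carbon, the radical at C20 closes 5-exo-trig onto the butenolide β-carbon C19 from the only face within reach (fixing C19), the α-lactone radical at C16 takes hydrogen from the face opposite the new bridge, and acid then removes tin to leave the methylene.

Step 13
Reactants: 29 cage diene; 30 (E)-but-2-enoic acid
Product: 32 target CNP0136584.3, via crotonate ester 31 (not isolated)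
Conditions: (E)-MeCH=CHCO2H (5 equiv), Co(salen) (5 mol %; salen = N,N′-bis(3,5-di-tert-butylsalicylidene)-1,2-cyclohexanediamine), N-fluoro-2,4,6-trimethylpyridinium triflate, PhSiH3, PhCF3, 0 → 25 °C; silica plug; then second-generation Hoveyda–Grubbs catalyst (10 mol %), toluene, 80 °C
Reagents that add atoms: (E)-but-2-enoic acid (C/C=C/C(=O)O)
Why: The Co–H species transfers a hydrogen atom to the CH2 end of the isopropenyl group, the tertiary C4 radical is oxidised through the alkylcobalt to a cation equivalent and captured by the acid oxygen of crotonic acid (O–C4 bond, ester 31), and the ruthenium alkylidene formed on the C10 vinyl group then closes onto the crotonate through a ruthenacyclobutane and releases propene (C1=C2 bond). The closest known reaction types are the metal-hydride radical-polar crossover hydroalkoxylation and hydroacyloxylation of 1,1-disubstituted alkenes and the ring-closing metathesis of acrylate or crotonate esters to α,β-unsaturated lactones. Ring A is the only ring formed; it closes by ring-closing metathesis as a seven-membered ring, which can hold only the cis alkene. No stereocentre is created (C4 carries two methyl groups) and C5 and C10 are not touched. The step needs hydrogen-atom transfer to the isopropenyl group rather than to the cage methylene or the vinyl group: the cage methylene lies between a quaternary and a bridgehead carbon, so its tertiary radical can neither isomerise nor be captured easily and should revert, the vinyl group would give only a secondary radical, crotonic acid is a poor radical acceptor, and in the metathesis the cage methylene is too hindered to load ruthenium.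

**Compound list**

1 | 2-methylcyclohex-2-en-1-one | CC1=CCCCC1=O | starting material
2 | isopropenylmagnesium bromide (prop-1-en-2-ylmagnesium bromide) | CC(=C)[Mg]Br | starting material
3 | chlorotrimethylsilane | C[Si](C)(C)Cl | starting material
4 | (S)-trimethyl{[2-methyl-3-(prop-1-en-2-yl)cyclohex-1-en-1-yl]oxy}silane | CC(=C)[C@@H]1CCCC(O[Si](C)(C)C)=C1C | intermediate
5 | bromoethene (vinyl bromide) | C=CBr | starting material
6 | (2S,3S)-2-ethenyl-2-methyl-3-(prop-1-en-2-yl)cyclohexan-1-one (ring B with C9 ketone; vinyl trans to isopropenyl) | C=C[C@]1(C)C(=O)CCC[C@H]1C(C)=C | intermediate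
7 | but-3-en-2-one (methyl vinyl ketone) | CC(=O)C=C | starting material
8 | diketone: 6 carrying a 3-oxobutyl group on C8 (C8 epimers) | C=C[C@]1(C)C(=O)C(CCC(C)=O)CC[C@H]1C(C)=C | intermediate
9 | bicyclic enone: ring B fused to cyclohexenone ring C (C12=O, C11=C9); 10β-methyl, 10α-vinyl, 5β-isopropenyl; C8 epimers | O=C1C=C2[C@@](C)(C=C)[C@H](C(C)=C)CCC2CC1 | intermediate
10 | tert-butyldimethylsilyl trifluoromethanesulfonate | CC(C)(C)[Si](C)(C)OS(=O)(=O)C(F)(F)F | starting material
11 | tert-butyldimethylsilyl dienol ether of 9 (C12–OSi; double bonds C11=C12 and C8=C9) | CC(C)(C)[Si](C)(C)OC1=CC2=C(CC1)CC[C@@H](C(C)=C)[C@]2(C)C=C | intermediate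
12 | 2,2-dimethoxyacetaldehyde | COC(OC)C=O | starting material
13 | γ-aldol adduct: enone 9 with a 1-hydroxy-2,2-dimethoxyethyl group on the α face of C8 (C14 β; carbinol epimers) | O=C1C=C2[C@@](C)(C=C)[C@H](C(C)=C)CC[C@]2(C(O)C(OC)OC)CC1 | intermediate
14 | α-keto acetal: enone with C8α–C(=O)–CH(OMe)2 | O=C1C=C2[C@@](C)(C=C)[C@H](C(C)=C)CC[C@]2(C(=O)C(OC)OC)CC1 | intermediate
15 | ethyl 2-(diethoxyphosphoryl)acrylate | C=C(C(=O)OCC)P(=O)(OCC)OCC | starting material
16 | iodomethane | CI | starting material
17 | Michael adduct: 14 with CH2CH(CO2Et)P(O)(OEt)2 on C13 (epimers at C13 and at the phosphonate carbon) | O=C1C=C2[C@@](C)(C=C)[C@H](C(C)=C)CC[C@]2(C(=O)C(OC)OC)CC1CC(C(=O)OCC)P(=O)(OCC)OCC | intermediate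
18 | methylated phosphonate: 13β-methyl, 13α-side chain (epimers at the phosphonate carbon) | O=C1C=C2[C@@](C)(C=C)[C@H](C(C)=C)CC[C@]2(C(=O)C(OC)OC)C[C@@]1(C)CC(C(=O)OCC)P(=O)(OCC)OCC | intermediate
19 | tricyclic keto ester: ring D closed with C16=C19; CO2Et on C16; CH(OMe)2 on C19; 13β-methyl; enone C11=C9 kept | O=C1C=C2[C@@](C)(C=C)[C@H](C(C)=C)CC[C@]23C[C@@]1(C)CC(C(=O)OCC)=C3C(OC)OC | intermediate
20 | aldehyde: 19 with CHO on C19 | O=C1C=C2[C@@](C)(C=C)[C@H](C(C)=C)CC[C@]23C[C@@]1(C)CC(C(=O)OCC)=C3C=O | intermediate
21 | butenolide enone: γ-lactone ring E (C17=O, O, C18H2) fused to ring D at C16=C19 | O=C1C=C2[C@@](C)(C=C)[C@H](C(C)=C)CC[C@]23C[C@@]1(C)CC1=C3COC1=O | intermediate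
22 | iodine | II | starting material
23 | α-iodoenone: 21 with iodine on C11 | O=C1C(I)=C2[C@@](C)(C=C)[C@H](C(C)=C)CC[C@]23C[C@@]1(C)CC1=C3COC1=O | intermediate
24 | ethynyltrimethylsilane | C#C[Si](C)(C)C | starting material
25 | silylalkyne: 21 with C≡C–SiMe3 on C11 | O=C1C(C#C[Si](C)(C)C)=C2[C@@](C)(C=C)[C@H](C(C)=C)CC[C@]23C[C@@]1(C)CC1=C3COC1=O | intermediate
26 | ethynyl enone: 21 with C≡CH on C11 | O=C1C(C#C)=C2[C@@](C)(C=C)[C@H](C(C)=C)CC[C@]23C[C@@]1(C)CC1=C3COC1=O | intermediate
27 | saturated ketone: 9β-H; C11–H with the ethynyl group endo (toward the butenolide) | O=C1[C@@H](C#C)[C@H]2[C@@](C)(C=C)[C@H](C(C)=C)CC[C@]23C[C@@]1(C)CC1=C3COC1=O | intermediate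
28 | vinylstannane: cage closed (C19–C20), C20=CH–SnBu3 (alkene geometry not defined) | CCCC[Sn](CCCC)(CCCC)C=C1[C@@H]2C(=O)[C@]3(C)C[C@@H]4C(=O)OC[C@]14[C@@]1(CC[C@@H](C(C)=C)[C@](C)(C=C)[C@H]21)C3 | intermediate
29 | cage diene: target without ring A; 10α-vinyl and 5β-isopropenyl; exocyclic methylene on C20; C16–H as in the target | C=C1[C@@H]2C(=O)[C@]3(C)C[C@@H]4C(=O)OC[C@]14[C@@]1(CC[C@@H](C(C)=C)[C@](C)(C=C)[C@H]21)C3 | intermediate
30 | (E)-but-2-enoic acid (crotonic acid) | C/C=C/C(=O)O | starting material
31 | crotonate ester: 29 with C4(CH3)2–O–C(=O)–CH=CH–CH3 (E) in place of the isopropenyl group | C=C1[C@@H]2C(=O)[C@]3(C)C[C@@H]4C(=O)OC[C@]14[C@@]1(CC[C@@H](C(C)(C)OC(=O)/C=C/C)[C@](C)(C=C)[C@H]21)C3 | intermediate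
32 | CNP0136584.3 | C=C1[C@@H]2C(=O)[C@]3(C)C[C@@H]4C(=O)OC[C@]14[C@@]1(CC[C@H]4C(C)(C)OC(=O)C=C[C@]4(C)[C@H]21)C3 | target

**Step count and risks**

Total step count: 13. Longest linear sequence: 13 steps (1 → 32).

Steps most likely to fail:

Step 13. The tertiary alkylcobalt or cation may lose a proton (alkene isomerisation) faster than the weakly nucleophilic conjugated acid captures it, and the electron-poor, β-substituted crotonate may close the ring slowly. The fallback sets out from 29. A Mukaiyama hydration of the isopropenyl group (Co(acac)2, PhSiH3, O2, THF, 25 °C) would trap the C4 radical with dioxygen and give the tertiary alcohol F1. Acylation (acryloyl chloride, i-Pr2NEt, DMAP, CH2Cl2) would give the acrylate F2. Ring-closing metathesis of this more reactive acrylate (second-generation Hoveyda–Grubbs catalyst, toluene, 80 °C) comes back to the route at 32.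

Step 7. The methyl group may go to the phosphonate carbanion and not to the C13 enolate, or the ring may close before methylation and leave a bridgehead C13–H. The fallback sets out from 14. Michael addition of the kinetic C13 enolate to ethyl acrylate (LiN(i-Pr)2, THF, −78 °C) would give the propanoate F3. A second enolisation and methylation (LiN(i-Pr)2, MeI), again anti to the C8 acyl group, would give the methylated ester F4, in which the ester α-CH2 is the only acidic position left. An intramolecular aldol addition onto the C19 ketone (LiN(SiMe3)2, THF, −78 → 0 °C) would give the β-hydroxy ester F5. Dehydration (SOCl2, pyridine, 0 °C) comes back to the route at 19.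

Step 12. The vinyl radical may take hydrogen from the tin hydride, or add to the nearby C10 vinyl group, before it reaches the hindered butenolide carbon. The fallback sets out from 27. Haloboration of the alkyne and protonolysis (B-iodo-9-borabicyclo[3.3.1]nonane, pentane, −20 °C; AcOH) would give the iodoalkene F6. A reductive Heck cyclisation through an alkenylpalladium species (Pd(OAc)2, PPh3, HCO2Na, Et4NCl, DMF, 80 °C) forms the same C19–C20 bond without a free radical and comes back to the route at 29; the C16 centre is then set by protonation of the palladium enolate.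

**Further compounds**

F1 | step 13 | tertiary alcohol: 29 with a 2-hydroxypropan-2-yl group on C5 | C=C1[C@@H]2C(=O)[C@]3(C)C[C@@H]4C(=O)OC[C@]14[C@@]1(CC[C@@H](C(C)(C)O)[C@](C)(C=C)[C@H]21)C3
F2 | step 13 | acrylate ester of F1 | C=C1[C@@H]2C(=O)[C@]3(C)C[C@@H]4C(=O)OC[C@]14[C@@]1(CC[C@@H](C(C)(C)OC(=O)C=C)[C@](C)(C=C)[C@H]21)C3
F3 | step 7 | propanoate: 14 with CH2CH2CO2Et on C13 (C13 epimers) | O=C1C=C2[C@@](C)(C=C)[C@H](C(C)=C)CC[C@]2(C(=O)C(OC)OC)CC1CCC(=O)OCC
F4 | step 7 | methylated ester: 13β-methyl, 13α-CH2CH2CO2Et | O=C1C=C2[C@@](C)(C=C)[C@H](C(C)=C)CC[C@]2(C(=O)C(OC)OC)C[C@@]1(C)CCC(=O)OCC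
F5 | step 7 | β-hydroxy ester: ring D closed, OH and CH(OMe)2 on C19, CO2Et on C16 (epimers at C16 and C19) | O=C1C=C2[C@@](C)(C=C)[C@H](C(C)=C)CC[C@]23C[C@@]1(C)CC(C(=O)OCC)C3(O)C(OC)OC
F6 | step 12 | iodoalkene: 27 with a 1-iodoethenyl group on C11 in place of ethynyl | O=C1[C@@H](C(I)=C)[C@H]2[C@@](C)(C=C)[C@H](C(C)=C)CC[C@]23C[C@@]1(C)CC1=C3COC1=O
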